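**Retrosynthetic overview**

1. Acid 28 comes from N-acyl oxazolidinone 26 (LiOOH); the (Z)-alkylidene of 26 comes from dienyl carbinol 23 by reductive 1,3-transposition (allylic diazene, loss of N2).
2. Key C6–C1' bond of 23: the 6-methyl-1,2-dioxan-6-ylium ion (from methyl peroxyketal 9) plus the 3-silyloxyalkylzinc 21. Reagent 21 is a homoenolate-type d3 synthon: the β-carbanion of the dienyl ketone, held at the carbinol oxidation level. Two natural acceptor carbons are joined, the dissonant 1,4-O,O array is made and C6 is set.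
3. Peroxyketal 9 comes from an Evans syn-aldol of 4-methylpent-4-enal (C2, C3), mesylation, ozonolysis in MeOH and 6-exo-tet peroxide closure with inversion at C3.
4. Zinc reagent 21 comes from dienyl triflate 15 (Birch ketone of 6-methoxy-1,1-dimethyltetralin) and acrolein (Nozaki–Hiyama–Kishi), then silylation, hydroboration and boron–zinc exchange.
5. Ring order: carbocycles A and B arrive with the tetralone (aromatic ring A is reduced in step 6); the 1,2-dioxane is the only ring built (step 4), before the fragments are joined.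

Locants used below: dioxane C3 and C6; side chain C1'–C3' (C1' on C6, C3' the alkene carbon); ring carbons by hexahydronaphthalene numbering.

Assumption: the SMILES is read literally, i.e. (2S,3S,6S) and the side chain cis to ring CH2-1 at the exocyclic alkene (formally Z).

**Route**

Step 1
Reactants: 1 2-methylprop-2-en-1-ol
Product: 3 4-methylpent-4-enal, via vinyl ether 2 (not isolated)
Conditions: BuOCH=CH2 (excess), Pd(OCOCF3)2 (0.5 mol %), 4,7-diphenyl-1,10-phenanthroline (0.5 mol %), Et3N (cat.), 75 °C; strip volatiles; neat, 130 °C, sealed tube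
Reagents that add atoms: butyl vinyl ether, C=COCCCC
Why: Pd-catalysed transfer vinylation followed by the aliphatic Claisen rearrangement of the allyl vinyl ether gives the γ,δ-unsaturated aldehyde; no stereocenter is formed.

Step 2
Reactants: 3 4-methylpent-4-enal; 4 (4S)-4-benzyl-3-propanoyl-1,3-oxazolidin-2-one
Product: 6 (4S)-4-benzyl-3-[(2S,3R)-3-hydroxy-2,6-dimethylhept-6-enoyl]-1,3-oxazolidin-2-one, via boron enolate 5 (not isolated)
Conditions: Bu2BOTf, i-Pr2NEt, CH2Cl2, 0 °C; then 3, −78 → 0 °C; pH 7 buffer, MeOH, 30% H2O2, 0 °C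
Reagents that add atoms: none
Why: Evans syn-aldol reaction: the (Z)-boron enolate reacts through a closed chair transition state on the face away from the benzyl group, which sets C2 (S) and C3 (R) together.

Step 3
Reactants: 6 (4S)-4-benzyl-3-[(2S,3R)-3-hydroxy-2,6-dimethylhept-6-enoyl]-1,3-oxazolidin-2-one
Product: 7 (4S)-4-benzyl-3-[(2S,3R)-3-(methanesulfonyloxy)-2,6-dimethylhept-6-enoyl]-1,3-oxazolidin-2-one
Conditions: MsCl, Et3N, CH2Cl2, 0 °C, 30 min
Reagents that add atoms: methanesulfonyl chloride, CS(=O)(=O)Cl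
Why: O-sulfonylation with retention turns the C3 hydroxyl into a leaving group; the α-proton of the branched imide lies in the imide plane (A(1,3) strain) and resists E1cB elimination under these conditions.

Step 4
Reactants: 7 (4S)-4-benzyl-3-[(2S,3R)-3-(methanesulfonyloxy)-2,6-dimethylhept-6-enoyl]-1,3-oxazolidin-2-one
Product: 9 (4S)-4-benzyl-3-[(2S)-2-[(3S)-6-methoxy-6-methyl-1,2-dioxan-3-yl]propanoyl]-1,3-oxazolidin-2-one (both C6 epimers), via hydroperoxy ketal 8 (not isolated)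
Conditions: O3, CH2Cl2/MeOH 4:1, NaHCO3, −78 °C (to first blue colour); N2 purge; concentrate below 20 °C; then Cs2CO3, DMF, 0 → 25 °C
Reagents that add atoms: ozone, [O-][O+]=O; methanol, CO
Why: Criegee ozonolysis of the 1,1-disubstituted alkene in methanol traps the ketone oxide as the α-methoxy hydroperoxide, and its peroxide anion closes the ring by 6-exo-tet SN2 displacement of the mesylate with inversion, turning C3 (R) into the required C3 (S); the C6 mixture is erased in step 10.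

Step 5
Reactants: 10 6-methoxy-3,4-dihydronaphthalen-1(2H)-one
Product: 11 6-methoxy-1,1-dimethyl-1,2,3,4-tetrahydronaphthalene
Conditions: TiCl4 (2 equiv), Me2Zn (2 equiv), CH2Cl2, −40 → 25 °C
Reagents that add atoms: dimethylzinc, C[Zn]C
Why: Reetz geminal dimethylation: Me2TiCl2 adds once to the ketone, the titanium alkoxide ionises to the p-methoxybenzylic cation and a second methyl is delivered; no stereocenter is formed.

Step 6
Reactants: 11 6-methoxy-1,1-dimethyl-1,2,3,4-tetrahydronaphthalene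
Product: 13 5,5-dimethyl-3,4,5,6,7,8-hexahydronaphthalen-2(1H)-one, via enol ether 12 (not isolated)
Conditions: Li, NH3(l), THF, t-BuOH, −33 °C; NH4Cl; then (CO2H)2, MeOH/H2O, 25 °C
Reagents that add atoms: water, O
Why: Birch reduction gives the 2,5-dihydroanisole with the tetrasubstituted ring-fusion alkene, and mild oxalic acid hydrolysis of the enol ether gives the β,γ-enone without conjugation; no stereocenter is formed.

Step 7
Reactants: 13 5,5-dimethyl-3,4,5,6,7,8-hexahydronaphthalen-2(1H)-one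
Product: 15 5,5-dimethyl-3,4,5,6,7,8-hexahydronaphthalen-2-yl trifluoromethanesulfonate, via lithium dienolate 14 (not isolated)
Conditions: LiN(i-Pr)2, THF, −78 °C; PhNTf2, −78 → 0 °C
Reagents that add atoms: N-phenylbis(trifluoromethanesulfonimide), O=S(=O)(N(c1ccccc1)S(=O)(=O)C(F)(F)F)C(F)(F)F
Why: Enol triflate formation: deprotonation at the doubly activated C1 (α to C=O and allylic) gives the linear dienolate, and O-sulfonylation fixes the C1=C2 double bond that the transposition in step 11 needs.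

Step 8
Reactants: 15 5,5-dimethyl-3,4,5,6,7,8-hexahydronaphthalen-2-yl trifluoromethanesulfonate; 16 prop-2-enal (acrolein)
Product: 18 1-(5,5-dimethyl-3,4,5,6,7,8-hexahydronaphthalen-2-yl)prop-2-en-1-ol (racemic), via alkenylchromium 17 (not isolated)
Conditions: CrCl2 (4 equiv), NiCl2 (2 mol %), DMF, 25 °C
Reagents that add atoms: none
Why: Nozaki–Hiyama–Kishi coupling: nickel-catalysed insertion into the alkenyl triflate and transfer to chromium give an alkenylchromium species that adds 1,2 to the aldehyde; the carbinol centre is racemic and is destroyed in step 11.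

Step 9
Reactants: 18 1-(5,5-dimethyl-3,4,5,6,7,8-hexahydronaphthalen-2-yl)prop-2-en-1-ol
Product: 19 triethyl{[1-(5,5-dimethyl-3,4,5,6,7,8-hexahydronaphthalen-2-yl)prop-2-en-1-yl]oxy}silane (racemic)
Conditions: Et3SiCl, imidazole, DMF, 0 °C
Reagents that add atoms: chlorotriethylsilane, CC[Si](Cl)(CC)CC
Why: Silyl ether protection under basic conditions keeps the acid-sensitive dienyl carbinol intact and masks the hydroxyl for the organometallic steps.

Step 10
Reactants: 19 triethyl{[1-(5,5-dimethyl-3,4,5,6,7,8-hexahydronaphthalen-2-yl)prop-2-en-1-yl]oxy}silane (2.2 equiv); 9 (4S)-4-benzyl-3-[(2S)-2-[(3S)-6-methoxy-6-methyl-1,2-dioxan-3-yl]propanoyl]-1,3-oxazolidin-2-one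
Product: 23 (4S)-4-benzyl-3-[(2S)-2-[(3S,6S)-6-[3-(5,5-dimethyl-3,4,5,6,7,8-hexahydronaphthalen-2-yl)-3-hydroxypropyl]-6-methyl-1,2-dioxan-3-yl]propanoyl]-1,3-oxazolidin-2-one (both carbinol epimers), via alkylborane 20 (not isolated), via dialkylzinc 21 (not isolated), via silyl ether 22 (not isolated)
Conditions: Et2BH (from BH3·SMe2 + 2 Et3B), Et2O, 0 → 25 °C; evaporate; Et2Zn (neat), 0 °C, then 0.1 mmHg, 40 °C; then 9 premixed with Me3SiOTf (1.1 equiv), CH2Cl2, −78 → −40 °C; aq. NaHCO3; then Bu4NF/AcOH, THF, 0 °C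
Reagents that add atoms: none
Why: Proposed new method: anti-Markovnikov hydroboration of the terminal vinyl group and boron–zinc exchange turn 19 into dialkylzinc 21, a homoenolate-type d3 reagent whose carbanionic carbon is β to the masked carbonyl carbon C3', while Me3SiOTf ionises 9 to the 6-methyl-1,2-dioxan-6-ylium ion, so two carbons that are both natural acceptors (ketal carbon C6 and the β-carbon) are joined and a 1,4-dioxygenated chain results; the half-chair cation keeps the C3 substituent pseudo-equatorial and takes the nucleophile along the axial trajectory through a chair-like transition state, which places the new chain cis to the C3 substituent (6S), whereas the carbinol centre is uncontrolled and removed in step 11; the closest known reaction types are Lewis-acid additions of allylsilanes and silyl enol ethers to peroxycarbenium ions and dialkylzinc additions to oxocarbenium ions generated from acetals.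

Step 11
Reactants: 23 (4S)-4-benzyl-3-[(2S)-2-[(3S,6S)-6-[3-(5,5-dimethyl-3,4,5,6,7,8-hexahydronaphthalen-2-yl)-3-hydroxypropyl]-6-methyl-1,2-dioxan-3-yl]propanoyl]-1,3-oxazolidin-2-one
Product: 26 (4S)-4-benzyl-3-[(2S)-2-[(3S,6S)-6-[(3Z)-3-(5,5-dimethyl-3,4,5,6,7,8-hexahydronaphthalen-2(1H)-ylidene)propyl]-6-methyl-1,2-dioxan-3-yl]propanoyl]-1,3-oxazolidin-2-one, via sulfonylhydrazine 24 (not isolated), via allylic diazene 25 (not isolated)
Conditions: PPh3/DEAD (premixed), N-methylmorpholine, −30 °C; 23; then 2-nitrobenzenesulfonylhydrazide, −30 °C, 2 h, then 23 °C, 3 h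
Reagents that add atoms: none
Why: Myers reductive 1,3-transposition: Mitsunobu N-alkylation, loss of sulfinic acid and retro-ene loss of N2 from the allylic diazene deliver hydrogen to ring C1 and move the double bond to the exocyclic position; because the central allyl carbon is substituted (ring C3), the side chain takes the inside position to avoid A(1,2) strain and ends up cis to C1, which is the (Z) geometry, and both carbinol epimers converge on it.

Step 12
Reactants: 26 (4S)-4-benzyl-3-[(2S)-2-[(3S,6S)-6-[(3Z)-3-(5,5-dimethyl-3,4,5,6,7,8-hexahydronaphthalen-2(1H)-ylidene)propyl]-6-methyl-1,2-dioxan-3-yl]propanoyl]-1,3-oxazolidin-2-one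
Product: 28 (2S)-2-[(3S,6S)-6-[(3Z)-3-(5,5-dimethyl-3,4,5,6,7,8-hexahydronaphthalen-2(1H)-ylidene)propyl]-6-methyl-1,2-dioxan-3-yl]propanoic acid, via peroxy acid 27 (not isolated)
Conditions: LiOH (2 equiv), 30% H2O2 (4 equiv), THF/H2O 3:1, 0 °C, 1 h; aq. Na2SO3, 0 °C; 1 M HCl to pH 3
Reagents that add atoms: hydrogen peroxide, OO
Why: Evans auxiliary cleavage by hydroperoxide anion attacks the exocyclic carbonyl selectively at 0 °C, which spares the base-sensitive β-peroxy stereocentres C2 and C3; sulfite reduces only the percarboxylate.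

**Compound list**

1 | 2-methylprop-2-en-1-ol | CC(=C)CO | starting material
2 | 3-(ethenyloxy)-2-methylprop-1-ene | CC(=C)COC=C | intermediate
3 | 4-methylpent-4-enal | CC(=C)CCC=O | intermediate
4 | (4S)-4-benzyl-3-propanoyl-1,3-oxazolidin-2-one | CCC(=O)N1[C@@H](Cc2ccccc2)COC1=O | starting material
5 | (Z)-dibutylboron enolate of 4 | C/C=C(\OB(CCCC)CCCC)N1[C@@H](Cc2ccccc2)COC1=O | intermediate
6 | (4S)-4-benzyl-3-[(2S,3R)-3-hydroxy-2,6-dimethylhept-6-enoyl]-1,3-oxazolidin-2-one | C=C(C)CC[C@@H](O)[C@H](C)C(=O)N1[C@@H](Cc2ccccc2)COC1=O | intermediate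
7 | (4S)-4-benzyl-3-[(2S,3R)-3-(methanesulfonyloxy)-2,6-dimethylhept-6-enoyl]-1,3-oxazolidin-2-one | C=C(C)CC[C@@H](OS(C)(=O)=O)[C@H](C)C(=O)N1[C@@H](Cc2ccccc2)COC1=O | intermediate
8 | (4S)-4-benzyl-3-[(2S,3R)-6-hydroperoxy-6-methoxy-3-(methanesulfonyloxy)-2-methylheptanoyl]-1,3-oxazolidin-2-one (C6 epimers) | COC(C)(OO)CC[C@@H](OS(C)(=O)=O)[C@H](C)C(=O)N1[C@@H](Cc2ccccc2)COC1=O | intermediate
9 | (4S)-4-benzyl-3-[(2S)-2-[(3S)-6-methoxy-6-methyl-1,2-dioxan-3-yl]propanoyl]-1,3-oxazolidin-2-one (C6 epimers) | C[C@H](C(=O)N1[C@@H](Cc2ccccc2)COC1=O)[C@@H]1CCC(C)(OC)OO1 | intermediate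
10 | 6-methoxy-3,4-dihydronaphthalen-1(2H)-one | COc1ccc2c(c1)CCCC2=O | starting material
11 | 6-methoxy-1,1-dimethyl-1,2,3,4-tetrahydronaphthalene | COc1ccc2c(c1)CCCC2(C)C | intermediate
12 | 6-methoxy-1,1-dimethyl-1,2,3,4,5,8-hexahydronaphthalene | COC1=CCC2=C(C1)CCCC2(C)C | intermediate
13 | 5,5-dimethyl-3,4,5,6,7,8-hexahydronaphthalen-2(1H)-one | O=C1CCC2=C(C1)CCCC2(C)C | intermediate
14 | lithium 5,5-dimethyl-3,4,5,6,7,8-hexahydronaphthalen-2-olate | [Li]OC1=CC2=C(CC1)C(C)(C)CCC2 | intermediate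
15 | 5,5-dimethyl-3,4,5,6,7,8-hexahydronaphthalen-2-yl trifluoromethanesulfonate | O=S(=O)(OC1=CC2=C(CC1)C(C)(C)CCC2)C(F)(F)F | intermediate
16 | prop-2-enal | C=CC=O | starting material
17 | dichloro(5,5-dimethyl-3,4,5,6,7,8-hexahydronaphthalen-2-yl)chromium | Cl[Cr](Cl)C1=CC2=C(CC1)C(C)(C)CCC2 | intermediate
18 | 1-(5,5-dimethyl-3,4,5,6,7,8-hexahydronaphthalen-2-yl)prop-2-en-1-ol (racemic) | C=CC(O)C1=CC2=C(CC1)C(C)(C)CCC2 | intermediate
19 | triethyl{[1-(5,5-dimethyl-3,4,5,6,7,8-hexahydronaphthalen-2-yl)prop-2-en-1-yl]oxy}silane (racemic) | C=CC(O[Si](CC)(CC)CC)C1=CC2=C(CC1)C(C)(C)CCC2 | intermediate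
20 | [3-(5,5-dimethyl-3,4,5,6,7,8-hexahydronaphthalen-2-yl)-3-(triethylsilyloxy)propyl]diethylborane | CCB(CC)CCC(O[Si](CC)(CC)CC)C1=CC2=C(CC1)C(C)(C)CCC2 | intermediate
21 | bis[3-(5,5-dimethyl-3,4,5,6,7,8-hexahydronaphthalen-2-yl)-3-(triethylsilyloxy)propyl]zinc | CC[Si](CC)(CC)OC(CC[Zn]CCC(O[Si](CC)(CC)CC)C1=CC2=C(CC1)C(C)(C)CCC2)C1=CC2=C(CC1)C(C)(C)CCC2 | intermediate
22 | triethylsilyl ether of 23 (same arrangement at C6, formal descriptor 6R; carbinol epimers) | C[C@H](C(=O)N1[C@@H](Cc2ccccc2)COC1=O)[C@@H]1CC[C@](C)(CCC(O[Si](CC)(CC)CC)C2=CC3=C(CC2)C(C)(C)CCC3)OO1 | intermediate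
23 | (4S)-4-benzyl-3-[(2S)-2-[(3S,6S)-6-[3-(5,5-dimethyl-3,4,5,6,7,8-hexahydronaphthalen-2-yl)-3-hydroxypropyl]-6-methyl-1,2-dioxan-3-yl]propanoyl]-1,3-oxazolidin-2-one (carbinol epimers) | C[C@H](C(=O)N1[C@@H](Cc2ccccc2)COC1=O)[C@@H]1CC[C@](C)(CCC(O)C2=CC3=C(CC2)C(C)(C)CCC3)OO1 | intermediate
24 | N-alkyl-N-(2-nitrobenzenesulfonyl)hydrazine from 23 (N on C3') | C[C@H](C(=O)N1[C@@H](Cc2ccccc2)COC1=O)[C@@H]1CC[C@](C)(CCC(N(N)S(=O)(=O)c2ccccc2[N+](=O)[O-])C2=CC3=C(CC2)C(C)(C)CCC3)OO1 | intermediate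
25 | allylic monoalkyl diazene from 24 | C[C@H](C(=O)N1[C@@H](Cc2ccccc2)COC1=O)[C@@H]1CC[C@](C)(CCC(N=N)C2=CC3=C(CC2)C(C)(C)CCC3)OO1 | intermediate
26 | (4S)-4-benzyl-3-[(2S)-2-[(3S,6S)-6-[(3Z)-3-(5,5-dimethyl-3,4,5,6,7,8-hexahydronaphthalen-2(1H)-ylidene)propyl]-6-methyl-1,2-dioxan-3-yl]propanoyl]-1,3-oxazolidin-2-one | C[C@H](C(=O)N1[C@@H](Cc2ccccc2)COC1=O)[C@@H]1CC[C@](C)(CC/C=C2/CCC3=C(CCCC3(C)C)C2)OO1 | intermediate
27 | (2S)-2-[(3S,6S)-6-[(3Z)-3-(5,5-dimethyl-3,4,5,6,7,8-hexahydronaphthalen-2(1H)-ylidene)propyl]-6-methyl-1,2-dioxan-3-yl]propaneperoxoic acid | C[C@H](C(=O)OO)[C@@H]1CC[C@](C)(CC/C=C2/CCC3=C(CCCC3(C)C)C2)OO1 | intermediate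
28 | (2S)-2-[(3S,6S)-6-[(3Z)-3-(5,5-dimethyl-3,4,5,6,7,8-hexahydronaphthalen-2(1H)-ylidene)propyl]-6-methyl-1,2-dioxan-3-yl]propanoic acid | C[C@H](C(=O)O)[C@@H]1CC[C@](C)(CC/C=C2/CCC3=C(CCCC3(C)C)C2)OO1 | target

**Step count and risks**

Total steps: 12. Longest linear sequence: 8 (steps 5 to 12); the peroxide branch (steps 1 to 4, then 10 to 12) is 7.

The three steps most likely to fail are step 10, step 11 and step 4.

Step 10 is the boldest. The dialkylzinc may not add to the peroxycarbenium ion, may attack the O–O bond, or the dienylic silyl ether may ionise under Me3SiOTf. Only one alkyl group of 21 is transferred. The fallback sets out from 9 (and from triflate 15 for the partner) and comes back at 23.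
- Peroxyketal 9 is ionised with catalytic Me3SiOTf in the presence of bis(trimethylsilyl)acetylene, a small π-nucleophile of the allylsilane class that adds axially. This gives (4S)-4-benzyl-3-[(2S)-2-[(3S,6R)-6-methyl-6-[(trimethylsilyl)ethynyl]-1,2-dioxan-3-yl]propanoyl]-1,3-oxazolidin-2-one F1.
- Buffered Bu4NF/AcOH gives (4S)-4-benzyl-3-[(2S)-2-[(3S,6R)-6-ethynyl-6-methyl-1,2-dioxan-3-yl]propanoyl]-1,3-oxazolidin-2-one F2.
- Triflate 15 is formylated (Pd(PPh3)4, CO, Bu3SnH) to 5,5-dimethyl-3,4,5,6,7,8-hexahydronaphthalene-2-carbaldehyde F3.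
- Zn(OTf)2/Et3N alkynylation of F3 with F2 gives (4S)-4-benzyl-3-[(2S)-2-[(3S,6R)-6-[3-(5,5-dimethyl-3,4,5,6,7,8-hexahydronaphthalen-2-yl)-3-hydroxyprop-1-yn-1-yl]-6-methyl-1,2-dioxan-3-yl]propanoyl]-1,3-oxazolidin-2-one F4.
- Diimide (2-nitrobenzenesulfonylhydrazide, Et3N) saturates only the alkyne and gives 23.

Step 11 can fail in two ways. The Mitsunobu alkylation of a hindered dienylic alcohol may go SN2' or eliminate, and PPh3 may attack the peroxide. The Z preference rests on the inside model for allylic diazenes with a substituted central carbon and is not proven for this ring. The fallback sets out from 23 and comes back at 26.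
- Dess–Martin oxidation gives (4S)-4-benzyl-3-[(2S)-2-[(3S,6R)-6-[3-(5,5-dimethyl-3,4,5,6,7,8-hexahydronaphthalen-2-yl)-3-oxopropyl]-6-methyl-1,2-dioxan-3-yl]propanoyl]-1,3-oxazolidin-2-one F5.
- TsNHNH2 gives its tosylhydrazone (4S)-4-benzyl-3-[(2S)-2-[(3S,6S)-6-[3-(5,5-dimethyl-3,4,5,6,7,8-hexahydronaphthalen-2-yl)-3-(tosylhydrazinylidene)propyl]-6-methyl-1,2-dioxan-3-yl]propanoyl]-1,3-oxazolidin-2-one F6.
- Catecholborane followed by NaOAc·3H2O generates diazene 25 by hydride addition to C=N and sulfinate loss, with no phosphine and no substitution at the carbinol carbon, and gives 26.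
- This fallback does not change the geometry-determining retro-ene. If the E/Z ratio is poor, the isomers would have to be separated on AgNO3-impregnated silica.

Step 4 may give E1cB elimination of the β-mesyloxy imide instead of substitution, or the peroxide anion may attack the imide. The fallback sets out from 7 and comes back at 9.
- DBU deliberately eliminates 7 to (4S)-4-benzyl-3-[(2E)-2,6-dimethylhepta-2,6-dienoyl]-1,3-oxazolidin-2-one F7.
- Selective ozonolysis of the electron-rich 1,1-disubstituted alkene in MeOH gives (4S)-4-benzyl-3-[(2E)-6-hydroperoxy-6-methoxy-2-methylhept-2-enoyl]-1,3-oxazolidin-2-one F8.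
- Et2NH in CF3CH2OH closes the dioxane by 6-exo oxa-Michael addition. This gives 9 together with its C2/C3 diastereomers, which are separated by chromatography, so stereocontrol is traded for robustness.

**Further compounds**

F1 | step 10 | (4S)-4-benzyl-3-[(2S)-2-[(3S,6R)-6-methyl-6-[(trimethylsilyl)ethynyl]-1,2-dioxan-3-yl]propanoyl]-1,3-oxazolidin-2-one | C[C@H](C(=O)N1[C@@H](Cc2ccccc2)COC1=O)[C@@H]1CC[C@](C)(C#C[Si](C)(C)C)OO1
F2 | step 10 | (4S)-4-benzyl-3-[(2S)-2-[(3S,6R)-6-ethynyl-6-methyl-1,2-dioxan-3-yl]propanoyl]-1,3-oxazolidin-2-one | C[C@H](C(=O)N1[C@@H](Cc2ccccc2)COC1=O)[C@@H]1CC[C@](C)(C#C)OO1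
F3 | step 10 | 5,5-dimethyl-3,4,5,6,7,8-hexahydronaphthalene-2-carbaldehyde | O=CC1=CC2=C(CC1)C(C)(C)CCC2
F4 | step 10 | (4S)-4-benzyl-3-[(2S)-2-[(3S,6R)-6-[3-(5,5-dimethyl-3,4,5,6,7,8-hexahydronaphthalen-2-yl)-3-hydroxyprop-1-yn-1-yl]-6-methyl-1,2-dioxan-3-yl]propanoyl]-1,3-oxazolidin-2-one | C[C@H](C(=O)N1[C@@H](Cc2ccccc2)COC1=O)[C@@H]1CC[C@](C)(C#CC(O)C2=CC3=C(CC2)C(C)(C)CCC3)OO1
F5 | step 11 | (4S)-4-benzyl-3-[(2S)-2-[(3S,6R)-6-[3-(5,5-dimethyl-3,4,5,6,7,8-hexahydronaphthalen-2-yl)-3-oxopropyl]-6-methyl-1,2-dioxan-3-yl]propanoyl]-1,3-oxazolidin-2-one | C[C@H](C(=O)N1[C@@H](Cc2ccccc2)COC1=O)[C@@H]1CC[C@](C)(CCC(=O)C2=CC3=C(CC2)C(C)(C)CCC3)OO1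
F6 | step 11 | (4S)-4-benzyl-3-[(2S)-2-[(3S,6S)-6-[3-(5,5-dimethyl-3,4,5,6,7,8-hexahydronaphthalen-2-yl)-3-(tosylhydrazinylidene)propyl]-6-methyl-1,2-dioxan-3-yl]propanoyl]-1,3-oxazolidin-2-one | C[C@H](C(=O)N1[C@@H](Cc2ccccc2)COC1=O)[C@@H]1CC[C@](C)(CCC(=NNS(=O)(=O)c2ccc(C)cc2)C2=CC3=C(CC2)C(C)(C)CCC3)OO1
F7 | step 4 | (4S)-4-benzyl-3-[(2E)-2,6-dimethylhepta-2,6-dienoyl]-1,3-oxazolidin-2-one | C=C(C)CC/C=C(\C)C(=O)N1[C@@H](Cc2ccccc2)COC1=O
F8 | step 4 | (4S)-4-benzyl-3-[(2E)-6-hydroperoxy-6-methoxy-2-methylhept-2-enoyl]-1,3-oxazolidin-2-one | COC(C)(OO)CC/C=C(\C)C(=O)N1[C@@H](Cc2ccccc2)COC1=O
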